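| setting | red | ochre | violet | zeta | gamma | delta | beta | alpha |
|---|---|---|---|---|---|---|---|---|
| substrate | 0.56 M | 0.56 M | 0.47 M | 1.2 M | 2.5 M | 0.30 M | 0.56 M | 0.15 M |
| reagent | 0.36 M | 0.94 M | 1.4 M | 0.500 M | 1.00 M | 1.40 M | 1.40 M | 1.40 M |
| remark | run made earlier | run made earlier | run made earlier |  |  |  |  |  |
| time |  |  |  | 1.0 h | 1.0 h | 1.0 h | 1.0 h | 1.0 h |

| run | time / min | target / % | substrate / % |
|---|---|---|---|
| red | 3.00 | 3.2 | 95.8 |
| red | 8.00 | 8.1 | 91.8 |
| red | 15.0 | 13.4 | 86.2 |
| red | 25.0 | 20.3 | 78.8 |
| red | 30.0 | 22.4 | 76.4 |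
| red | 40.0 | 26.8 | 71.8 |
| ochre | 8.00 | 19.3 | 80.6 |
| ochre | 15.0 | 31.7 | 66.8 |
| ochre | 20.0 | 38.0 | 60.1 |
| ochre | 30.0 | 47.6 | 48.5 |
| ochre | 40.0 | 55.2 | 39.1 |
| violet | 4.00 | 15.2 | 84.4 |
| violet | 10.0 | 33.9 | 66.6 |
| violet | 20.0 | 51.7 | 45.4 |
| violet | 30.0 | 62.5 | 32.6 |
| violet | 40.0 | 67.8 | 23.9 |

(scatter of a reading: 0.5 percentage points)



1. ranking by amount of target, in percent of the substrate charged, from high to low, at 1.0 h (zeta / gamma / delta / beta / alpha)
2. the amount of target, in percent of the substrate charged of the flask you put first, at 1.0 h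
3. the amount of target, in percent of the substrate charged of the flask you put last, at 1.0 h

- I had to decide which of the five flasks to charge next for the most target at 1.0 h, so I asked first where each must end: taking substrate and reagent to fall one for one, a flask short of reagent stops losing substrate when the share of substrate gone equals its charge ratio, 41.7% for zeta and 40.0% for gamma, with reagent the limiting reagent in both .

- Then I asked how fast that end is approached: I integrated rate = k[S][R], where [S] and [R] are the concentrations of substrate and reagent, and the last reading of each run gave 0.0308 M⁻¹ min⁻¹ in red, 0.0321 M⁻¹ min⁻¹ in ochre and 0.0305 M⁻¹ min⁻¹ in violet, so I carried their mean 0.0311 M⁻¹ min⁻¹, the forward constant k.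

- With k, the reach, meaning the share of charged substrate that has passed by a given time, came at 1.0 h to 91.3% for alpha, 89.7% for delta, 86.4% for beta, 38.5% for gamma and 34.3% for zeta.

- The readings of target fell short of the substrate gone, by 8.3 percentage points in violet at 40.0 min and 1.4 points in red at 40.0 min, so I took reach as a ceiling on target and not as a forecast of it, and I decided to charge alpha, whose reach was higher than any other, and to drop gamma and zeta, whose reaches stood lower than beta's.

- The forecast gave alpha > delta > beta > zeta > gamma, with 84.5% for the first and 22.6% for the last; it put gamma below zeta, the reverse of my order of reach, with this caution: “The zeta and gamma order depends on the squared loss, which extrapolates beyond the tested concentrations.”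

- The flasks gave alpha > delta > beta > zeta > gamma, with alpha at 80.4%, zeta at 28.1% and gamma at 25.6%.

    target → over-reaction product (k = 3.30 × 10⁻⁵ s⁻¹)
    substrate + reagent → target + by-product (k = 5.20 × 10⁻⁴ M⁻¹ s⁻¹)
    target + by-product → side product (k = 1.70 × 10⁻⁴ M⁻¹ s⁻¹)

- In alpha 8.69% of the substrate remained, so 91.3% had passed against my reach of 91.3%, while target stood 11 points below that reach, with 7.03% as over-reaction product and 3.85% as side product. I reckoned the neighbour the same way: alpha charged with 0.35 M of reagent in place of 1.40 M had, with 0.0311 M⁻¹ min⁻¹, a reach of 44.2% at 1.0 h, and that flask held 55.7% of its substrate still unreacted and 40.8% as target.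

The runs stem from a simulated flask for substances that don't exist.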